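**Retrosynthetic overview**
1. Target 9 comes from its 18-fold benzyl ether 8 by one global hydrogenolysis.
2. 8 ⇒ 7 + 6 and 7 ⇒ 2 + 6. These are two C4→C8 flavanyl-cation arylations that grow the chain from the lower catechin unit upward, and building block 6 is used twice.
3. 6 ⇒ 5 by making a C4–O bond through benzylic C–H oxidation. This installs the leaving group needed in line 2.
4. Key disconnection: the C3–O(galloyl) bond of 5 ⇒ alcohol 2 + acid 3 with inversion (3S → 3R). One step installs the ester and the 2,3-cis stereochemistry, so cheap (+)-catechin supplies all three flavan units.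
5. No ring is formed. All chroman, catechol and galloyl rings are bought intact, and the units are joined in the order lower → middle → upper.

Assumption: the SMILES is read as epicatechin-3-O-gallate-(4β→8)-epicatechin-3-O-gallate-(4β→8)-catechin (upper and middle units 2R,3R, 3,4-trans/4β; lower unit 2R,3S), and 3,4,5-tris(benzyloxy)benzoic acid is bought as such.

**Step 1**
Reactants: 1 (+)-catechin
Product: 2 tetra-O-benzyl-(+)-catechin
Conditions: BnBr (4.4 equiv), K2CO3 (5 equiv), DMF, Ar, 0 °C → rt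
Reagents that add atoms: benzyl bromide, BrCc1ccccc1
Why: In this Williamson ether synthesis K2CO3 deprotonates only the four phenols, so the secondary 3-OH stays free and no stereocenter is touched.

**Step 2**
Reactants: 2 tetra-O-benzyl-(+)-catechin; 3 3,4,5-tris(benzyloxy)benzoic acid
Product: 5 hepta-O-benzyl-(−)-epicatechin 3-O-gallate, via catechin-3-yl diphenylphosphinite 4 (not isolated)
Conditions: Ph2PCl (1.1 equiv), Et3N (1.2 equiv), DMAP (cat.), toluene, 0 °C → rt, filter under Ar; then 3 (1.3 equiv), 2,6-dimethyl-1,4-benzoquinone (1.1 equiv), toluene–CH2Cl2 (0.5 M), 0 °C → rt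
Reagents that add atoms: chlorodiphenylphosphine, ClP(c1ccccc1)c1ccccc1 (its Ph2P group sits in intermediate 4 only and is absent from 5)
Why: Proposed new method: stereoinvertive dehydrative galloylation of a 2,3-trans-flavan-3-ol, a substrate class on which C3 activation classically ends in 1,2-aryl shift or elimination and on which this condensation has not been shown; P(III) of 4 adds to the unhindered quinone oxygen to give an alkoxy(aryloxy)diphenylphosphonium phenoxide, the phenoxide deprotonates 3, and the tight gallate ion pair displaces Ph2P(O)OAr at C3 by SN2 from the α-face (3S → 3R, C3–O bond formed); because the P–O–C3 bond is made beforehand no acyloxyphosphonium (retention) channel exists, the bulky phosphonium holds the C-ring in the diequatorial half-chair where neither the B-ring nor any C–H is antiperiplanar to C3–O (phenonium formation and E2 are switched off), and the 1,3-positions (O1, C4a) carry no axial substituents so the backside corridor is open; the closest known reaction type is the Mukaiyama oxidation–reduction condensation/Mitsunobu inversion of hindered secondary alcohols such as menthol.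

**Step 3**
Reactants: 5 hepta-O-benzyl-(−)-epicatechin 3-O-gallate
Product: 6 4β-(2-ethoxyethoxy)-hepta-O-benzyl-(−)-epicatechin 3-O-gallate
Conditions: DDQ (2 equiv), 2-ethoxyethanol (10 equiv), CH2Cl2, rt
Reagents that add atoms: 2-ethoxyethanol, CCOCCO
Why: DDQ benzylic oxidation (hydride abstraction) occurs at C4, the only C–H conjugated with the 5,7-dialkoxy A-ring, and the cation is trapped by the alcohol from the β-face anti to the axial 3α-gallate, giving the 3,4-trans (4S) ether while plain benzyl ethers survive.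

**Step 4**
Reactants: 6 4β-(2-ethoxyethoxy)-hepta-O-benzyl-(−)-epicatechin 3-O-gallate; 2 tetra-O-benzyl-(+)-catechin (4 equiv, excess recovered)
Product: 7 protected dimer [hepta-O-benzyl-epicatechin gallate]-(4β→8)-[tetra-O-benzylcatechin]
Conditions: TMSOTf (0.2 equiv), CH2Cl2, −78 °C; aq. NaHCO3
Reagents that add atoms: none
Why: In this Lewis-acid-catalysed Friedel–Crafts-type procyanidin condensation the flavan-4-yl cation is shielded on its α-face by the participating 3α-galloyl carbonyl, so C8 of 2 (its most nucleophilic position) attacks from the β-face and sets the 3,4-trans (4β) center, while the excess of 2 suppresses further chain growth.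

**Step 5**
Reactants: 6 4β-(2-ethoxyethoxy)-hepta-O-benzyl-(−)-epicatechin 3-O-gallate; 7 protected dimer (2.5 equiv, excess recovered)
Product: 8 protected trimer (18 benzyl ethers, free 3-OH on the lower unit)
Conditions: TMSOTf (0.2 equiv), CH2Cl2, −78 → −40 °C; aq. NaHCO3
Reagents that add atoms: none
Why: This is the same Friedel–Crafts-type flavanyl-cation arylation, in which the free C8 of the epicatechin-gallate unit of 7 is the most accessible and nucleophilic site and galloyl participation again enforces β-attack, setting the second 4β center.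

**Step 6**
Reactants: 8 protected trimer
Product: 9 epicatechin-3-O-gallate-(4β→8)-epicatechin-3-O-gallate-(4β→8)-catechin (target)
Conditions: H2 (1 atm), 20% Pd(OH)2/C, THF–MeOH–H2O, rt; Sephadex LH-20
Reagents that add atoms: none
Why: Neutral catalytic hydrogenolysis cleaves all 18 aryl benzyl ethers and leaves the gallate esters, the acid-labile interflavan bonds and all eight stereocenters untouched.

**Compound list**
1 | (+)-catechin, (2R,3S)-2-(3,4-dihydroxyphenyl)chromane-3,5,7-triol | O[C@H]1Cc2c(O)cc(O)cc2O[C@@H]1c1ccc(O)c(O)c1 | starting material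
2 | 5,7,3',4'-tetra-O-benzyl-(+)-catechin (2R,3S; 3-OH free) | O[C@H]1Cc2c(OCc5ccccc5)cc(OCc5ccccc5)cc2O[C@@H]1c1ccc(OCc5ccccc5)c(OCc5ccccc5)c1 | intermediate
3 | 3,4,5-tris(benzyloxy)benzoic acid | OC(=O)c1cc(OCc2ccccc2)c(OCc2ccccc2)c(OCc2ccccc2)c1 | starting material
4 | (2R,3S)-5,7,3',4'-tetra-O-benzylcatechin-3-yl diphenylphosphinite | c6ccccc6P(c6ccccc6)O[C@H]1Cc2c(OCc5ccccc5)cc(OCc5ccccc5)cc2O[C@@H]1c1ccc(OCc5ccccc5)c(OCc5ccccc5)c1 | intermediate (not isolated)
5 | 5,7,3',4'-tetra-O-benzyl-(−)-epicatechin 3-O-(3,4,5-tri-O-benzylgallate) (2R,3R) | O=C(O[C@@H]1Cc2c(OCc5ccccc5)cc(OCc5ccccc5)cc2O[C@@H]1c1ccc(OCc5ccccc5)c(OCc5ccccc5)c1)c1cc(OCc5ccccc5)c(OCc5ccccc5)c(OCc5ccccc5)c1 | intermediate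
6 | (2R,3R,4S)-4β-(2-ethoxyethoxy) derivative of 5 (2,3-cis, 3,4-trans) | O=C(O[C@@H]1[C@@H](OCCOCC)c2c(OCc5ccccc5)cc(OCc5ccccc5)cc2O[C@@H]1c1ccc(OCc5ccccc5)c(OCc5ccccc5)c1)c1cc(OCc5ccccc5)c(OCc5ccccc5)c(OCc5ccccc5)c1 | intermediate
7 | [hepta-O-benzyl-epicatechin 3-O-gallate]-(4β→8)-[tetra-O-benzylcatechin]; upper unit 2R,3R, 3,4-trans; lower unit 2R,3S with free 3-OH | O=C(O[C@@H]1[C@@H](c2c(OCc5ccccc5)cc(OCc5ccccc5)c3c2O[C@H](c2ccc(OCc5ccccc5)c(OCc5ccccc5)c2)[C@@H](O)C3)c2c(OCc5ccccc5)cc(OCc5ccccc5)cc2O[C@@H]1c1ccc(OCc5ccccc5)c(OCc5ccccc5)c1)c1cc(OCc5ccccc5)c(OCc5ccccc5)c(OCc5ccccc5)c1 | intermediate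
8 | [hepta-O-benzyl-epicatechin 3-O-gallate]-(4β→8)-[hepta-O-benzyl-epicatechin 3-O-gallate]-(4β→8)-[tetra-O-benzylcatechin] | O=C(O[C@@H]1[C@@H](c2c(OCc5ccccc5)cc(OCc5ccccc5)c3c2O[C@H](c2ccc(OCc5ccccc5)c(OCc5ccccc5)c2)[C@@H](O)C3)c2c(OCc5ccccc5)cc(OCc5ccccc5)c([C@H]3c4c(OCc5ccccc5)cc(OCc5ccccc5)cc4O[C@H](c4ccc(OCc5ccccc5)c(OCc5ccccc5)c4)[C@@H]3OC(=O)c3cc(OCc5ccccc5)c(OCc5ccccc5)c(OCc5ccccc5)c3)c2O[C@@H]1c1ccc(OCc5ccccc5)c(OCc5ccccc5)c1)c1cc(OCc5ccccc5)c(OCc5ccccc5)c(OCc5ccccc5)c1 | intermediate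
9 | epicatechin-3-O-gallate-(4β→8)-epicatechin-3-O-gallate-(4β→8)-catechin (CNP0269915.2) | O=C(O[C@@H]1[C@@H](c2c(O)cc(O)c3c2O[C@H](c2ccc(O)c(O)c2)[C@@H](O)C3)c2c(O)cc(O)c([C@H]3c4c(O)cc(O)cc4O[C@H](c4ccc(O)c(O)c4)[C@@H]3OC(=O)c3cc(O)c(O)c(O)c3)c2O[C@@H]1c1ccc(O)c(O)c1)c1cc(O)c(O)c(O)c1 | target

**Total step count:** 6. **Longest linear sequence:** 6 (1 → 2 → 5 → 6 → 7 → 8 → 9).

**Three steps most likely to fail**

Step 2 (the proposed new step). The electron-rich B-ring may still participate through the diaxial conformer. That would give a phenonium ion and then the retained catechin gallate or a 2-acyloxyisoflavan. E2 elimination may also give the flav-3-ene. The fallback uses only known chemistry and sets out from 2. Dess–Martin periodinane in wet CH2Cl2 gives (2R)-5,7,3',4'-tetra-O-benzylflavan-3-one F1. L-Selectride/LiBr in THF at −78 °C delivers hydride to the β-face anti to the 2-aryl group and gives 5,7,3',4'-tetra-O-benzyl-(−)-epicatechin F2. Steglich esterification of F2 with 3 (DCC, DMAP, CH2Cl2) comes back to the route at 5, at a cost of two extra steps.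

Step 3. The electron-withdrawing 3-O-galloyl group slows hydride abstraction at C4, so over-oxidation or attack on benzyl ethers may compete. The fallback changes the order of events and sets out from 5. Methanolysis (K2CO3, MeOH–THF) frees 5,7,3',4'-tetra-O-benzyl-(−)-epicatechin F2, which keeps the inverted C3. DDQ/2-ethoxyethanol on this free alcohol gives (2R,3R,4S)-5,7,3',4'-tetra-O-benzyl-4β-(2-ethoxyethoxy)epicatechin F3. Steglich esterification of F3 with 3 (DCC, DMAP) comes back to the route at 6.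

Step 5. Building block 6 still has a free C8 of its own, so it can self-condense. The product 8 can also be extended to a tetramer, and C6 attack may compete. The fallback caps the electrophile with a halogen and sets out from 6. NBS in CH2Cl2 at −40 °C gives the 8-bromo derivative of 6, 8-bromo-4β-(2-ethoxyethoxy)-hepta-O-benzyl-epicatechin 3-O-gallate F4, which can act only as an electrophile. Equimolar TMSOTf-catalysed coupling of F4 with 7 gives the 8-bromo-capped protected trimer F5, which cannot grow further. H2, Pd(OH)2/C and Et3N then remove the bromine and all 18 benzyl groups in one operation, coming back to the route at 9.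

**Further compounds**
F1 | step 2 | (2R)-5,7,3',4'-tetra-O-benzylflavan-3-one | O=C1Cc2c(OCc5ccccc5)cc(OCc5ccccc5)cc2O[C@@H]1c1ccc(OCc5ccccc5)c(OCc5ccccc5)c1
F2 | step 2 | 5,7,3',4'-tetra-O-benzyl-(−)-epicatechin (2R,3R) | O[C@@H]1Cc2c(OCc5ccccc5)cc(OCc5ccccc5)cc2O[C@@H]1c1ccc(OCc5ccccc5)c(OCc5ccccc5)c1
F3 | step 3 | (2R,3R,4S)-5,7,3',4'-tetra-O-benzyl-4β-(2-ethoxyethoxy)epicatechin | O[C@@H]1[C@@H](OCCOCC)c2c(OCc5ccccc5)cc(OCc5ccccc5)cc2O[C@@H]1c1ccc(OCc5ccccc5)c(OCc5ccccc5)c1
F4 | step 5 | 8-bromo-4β-(2-ethoxyethoxy)-hepta-O-benzyl-epicatechin 3-O-gallate | O=C(O[C@@H]1[C@@H](OCCOCC)c2c(OCc5ccccc5)cc(OCc5ccccc5)c(Br)c2O[C@@H]1c1ccc(OCc5ccccc5)c(OCc5ccccc5)c1)c1cc(OCc5ccccc5)c(OCc5ccccc5)c(OCc5ccccc5)c1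
F5 | step 5 | 8-bromo-capped protected trimer (Br at C8 of the upper unit of 8) | O=C(O[C@@H]1[C@@H](c2c(OCc5ccccc5)cc(OCc5ccccc5)c3c2O[C@H](c2ccc(OCc5ccccc5)c(OCc5ccccc5)c2)[C@@H](O)C3)c2c(OCc5ccccc5)cc(OCc5ccccc5)c([C@H]3c4c(OCc5ccccc5)cc(OCc5ccccc5)c(Br)c4O[C@H](c4ccc(OCc5ccccc5)c(OCc5ccccc5)c4)[C@@H]3OC(=O)c3cc(OCc5ccccc5)c(OCc5ccccc5)c(OCc5ccccc5)c3)c2O[C@@H]1c1ccc(OCc5ccccc5)c(OCc5ccccc5)c1)c1cc(OCc5ccccc5)c(OCc5ccccc5)c(OCc5ccccc5)c1
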